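**Strategy.** The hydroazulene is cut at two bonds: C3a–C8a, the ring-fusion bond shared by the five- and seven-membered rings (methyl-bearing quaternary carbon to tertiary carbinol), and C5–C6, the vicinal dioxygenated bond of the seven-membered ring. Each is the product bond of a reductive carbonyl coupling, so the bicycle unfolds to an acyclic C15 keto-enal-dione with one stereocentre, made by an organocatalytic Michael addition. One SmI2 cascade (ketone–enal coupling, then keto-aldehyde pinacol) closes both rings and sets four stereocentres. The feature exploited is that C8a and C6 are ketone-derived carbinols, C5 an aldehyde-derived carbinol and C3a the β-carbon of that aldehyde. C5 is then reset by oxidation and directed reduction before acylation.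

Key step: step 6

Remark: the target SMILES is read as (1R,3aR,5R,6R,8aS). All bicyclic compounds are numbered as the target ester: C1 isopropyl carbon, C3a methyl-bearing fusion carbon, C5 ester carbon, C6 methyl carbinol, C8a hydroxylated fusion carbon. "Lower face" is the face of the 3a-methyl and 8a-hydroxyl groups, "upper face" the opposite one. Compound 11 is drawn as its 2E isomer; any 2Z isomer should converge in step 6 because that double bond is consumed. Compounds 1, 2, 4, 7 and 16 are commercial.

Step 1
Reactants: 1 3-methylbutanal; 2 but-3-en-2-one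
Product: 3 (2R)-5-oxo-2-(propan-2-yl)hexanal
Conditions: (R)-2-(methoxydiphenylmethyl)pyrrolidine (5 mol %), ethyl 3,4-dihydroxybenzoate (20 mol %), neat, 4 °C
Reagents that add atoms: none
Why: Enamine-mediated organocatalytic Michael addition of an aldehyde to a vinyl ketone, in which the diarylmethyl group of the (R)-pyrrolidine shields one face of the (E)-enamine of 1 so that the catechol-activated enone adds to the other face and sets the (R)-stereocentre, while the α-branched product no longer forms an enamine and should not racemise.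

Step 2
Reactants: 3 (2R)-5-oxo-2-(propan-2-yl)hexanal; 4 2-(2-bromoethyl)-2-methyl-1,3-dioxolane
Product: 6 (5R)-6-hydroxy-8-(2-methyl-1,3-dioxolan-2-yl)-5-(propan-2-yl)octan-2-one (both C6 epimers), via Grignard reagent 5 (not isolated)
Conditions: 4, Mg, THF, 25 °C; then 3, THF, −78 °C; aq. NH4Cl
Reagents that add atoms: none
Why: Grignard 1,2-addition that at −78 °C should be chemoselective for the aldehyde over the methyl ketone, the new carbinol centre forming as an epimer mixture that is irrelevant because step 4 makes it a ketone, and the existing stereocentre no longer being α to a carbonyl.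

Step 3
Reactants: 6 (5R)-6-hydroxy-8-(2-methyl-1,3-dioxolan-2-yl)-5-(propan-2-yl)octan-2-one; 7 (Z)-1-bromo-2-ethoxyethene
Product: 9 (1Z,6R)-1-ethoxy-3-methyl-9-(2-methyl-1,3-dioxolan-2-yl)-6-(propan-2-yl)non-1-ene-3,7-diol (C3/C7 epimer mixture), via (Z)-2-ethoxyvinyllithium 8 (not isolated)
Conditions: 7 (2.6 equiv), n-BuLi (2.5 equiv), THF, −78 °C; then 6, −78 → −40 °C; aq. NaHCO3; Et3N-deactivated silica
Reagents that add atoms: none
Why: Bromine–lithium exchange followed by 1,2-addition of the vinyllithium, in which one equivalent of 8 is spent on the hydroxyl and the next adds to the only carbonyl (the methyl ketone) to give a tertiary carbinol (epimer mixture, destroyed in step 5) that carries a masked formylmethylene unit.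

Step 4
Reactants: 9 (1Z,6R)-1-ethoxy-3-methyl-9-(2-methyl-1,3-dioxolan-2-yl)-6-(propan-2-yl)non-1-ene-3,7-diol
Product: 10 (4R,8Z)-9-ethoxy-7-hydroxy-7-methyl-1-(2-methyl-1,3-dioxolan-2-yl)-4-(propan-2-yl)non-8-en-3-one (both C7 epimers)
Conditions: SO3·pyridine, DMSO, iPr2NEt, CH2Cl2, 0 °C
Reagents that add atoms: none
Why: Parikh–Doering oxidation converts the only secondary alcohol into the ketone under basic, non-acidic conditions that should spare the acid-labile hydroxy enol ether and the dioxolane, and the amine base is too weak to enolise the hindered tertiary α-C–H, so the stereocentre is kept.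

Step 5
Reactants: 10 (4R,8Z)-9-ethoxy-7-hydroxy-7-methyl-1-(2-methyl-1,3-dioxolan-2-yl)-4-(propan-2-yl)non-8-en-3-one
Product: 11 (2E,6R)-3-methyl-7,10-dioxo-6-(propan-2-yl)undec-2-enal
Conditions: 1 M HCl, THF, 23 °C
Reagents that add atoms: water, O
Why: Acid-catalysed hydrolysis with allylic 1,3-transposition of the 3-hydroxy enol ether (net formyl-olefination of the ketone) should release the enal, mainly as the E isomer, while the same acid hydrolyses the dioxolane, and dilute acid at room temperature should not enolise the α-branched ketone.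

Step 6
Reactants: 11 (2E,6R)-3-methyl-7,10-dioxo-6-(propan-2-yl)undec-2-enal
Product: 13 (1R,3aR,5S,6R,8aS)-3a,6-dimethyl-1-(propan-2-yl)decahydroazulene-5,6,8a-triol, via cyclopentanol keto-aldehyde 12 (not isolated)
Conditions: SmI2 (5 equiv), HMPA (10 equiv), t-BuOH (3 equiv), THF, −78 → 0 °C, slow addition of 11 (0.01 M final); aq. Rochelle salt
Reagents that add atoms: none
Why: SmI2 transfers four electrons in all: a samarium ketyl at C7 of 11 (or the equivalent enal radical anion) closes the cyclopentane by 5-exo-trig attack on the enal β-carbon C3, t-BuOH C-protonates the resulting samarium enolate to unveil aldehyde 12, and the ketyl of that aldehyde closes the cycloheptane by 7-exo-trig addition of C1 to the samarium-bound C10 ketone (pinacol). The closest known reactions are the SmI2 ketyl–olefin cyclisation of ketones onto α,β-unsaturated carbonyl compounds and the SmI2 pinacol cyclisation of keto-aldehydes, run here as one sequenced cascade. In the chair-like 5-exo transition state the isopropyl group on C6 is pseudo-equatorial and the HMPA-laden ketyl oxygen points away from the enal, so the quaternary methyl carbon (target C3a) and the tertiary carbinol (C8a) should form with methyl, hydroxyl and isopropyl on one face and with the CH2CHO and 3-oxobutyl arms cis on the other, which is the cis ring fusion of the target. In the pinacol closure samarium bridging holds the two new oxygens cis, and they are expected on the upper face, away from the bulky samarium alkoxide at C8a and the angular methyl group, which sets C6 as in the target and leaves C5 epimeric; C5 is deliberately not relied on because steps 7 and 8 reset it. The step needs the cyclopentane to close before any pinacol and the enolate to be protonated before it can add to the C10 ketone: the first is secured by the fast 5-exo mode and the easy reduction of the enal, the second by t-BuOH, which protonates the enolate but is too weak a donor to reduce the ketyls, and the trans relation of alkoxide and CH2CHO arm keeps the aldehyde from being masked as a lactol.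

Step 7
Reactants: 13 (1R,3aR,5S,6R,8aS)-3a,6-dimethyl-1-(propan-2-yl)decahydroazulene-5,6,8a-triol
Product: 14 (1R,3aR,6R,8aS)-6,8a-dihydroxy-3a,6-dimethyl-1-(propan-2-yl)octahydroazulen-5(1H)-one
Conditions: SO3·pyridine, DMSO, iPr2NEt, CH2Cl2, 0 → 23 °C
Reagents that add atoms: none
Why: Parikh–Doering oxidation of the single secondary alcohol should give the α-hydroxy ketone without C–C cleavage of the diol and without touching the two tertiary alcohols, so C5 is erased on purpose and C6 is unaffected.

Step 8
Reactants: 14 (1R,3aR,6R,8aS)-6,8a-dihydroxy-3a,6-dimethyl-1-(propan-2-yl)octahydroazulen-5(1H)-one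
Product: 15 (1R,3aR,5R,6R,8aS)-3a,6-dimethyl-1-(propan-2-yl)decahydroazulene-5,6,8a-triol
Conditions: Me4NBH(OAc)3, MeCN/AcOH, −20 °C
Reagents that add atoms: none
Why: Hydroxyl-directed triacetoxyborohydride reduction (Saksena–Evans type), in which the C6 hydroxyl exchanges onto boron and delivers hydride to the upper face of the C5 ketone, also the face remote from the angular methyl group, so the C5 hydroxyl should form on the lower face, trans to the C6 hydroxyl as in the target.

Step 9
Reactants: 15 (1R,3aR,5R,6R,8aS)-3a,6-dimethyl-1-(propan-2-yl)decahydroazulene-5,6,8a-triol; 16 4-methoxybenzoyl chloride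
Product: 17 (1R,3aR,5R,6R,8aS)-6,8a-dihydroxy-3a,6-dimethyl-1-(propan-2-yl)decahydroazulen-5-yl 4-methoxybenzoate
Conditions: 16 (1.2 equiv), DMAP, Et3N, CH2Cl2, 0 → 23 °C
Reagents that add atoms: none
Why: DMAP-catalysed acyl transfer (Steglich-type acylation) should be selective for the only secondary hydroxyl because both tertiary hydroxyls are far less reactive, and no stereocentre is touched.

**Compound list**

1 | 3-methylbutanal | CC(C)CC=O | starting material
2 | but-3-en-2-one | CC(=O)C=C | starting material
3 | (2R)-5-oxo-2-(propan-2-yl)hexanal | CC(=O)CC[C@H](C(C)C)C=O | intermediate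
4 | 2-(2-bromoethyl)-2-methyl-1,3-dioxolane | CC1(CCBr)OCCO1 | starting material
5 | [2-(2-methyl-1,3-dioxolan-2-yl)ethyl]magnesium bromide | CC1(CC[Mg]Br)OCCO1 | intermediate
6 | (5R)-6-hydroxy-8-(2-methyl-1,3-dioxolan-2-yl)-5-(propan-2-yl)octan-2-one (both C6 epimers) | CC(=O)CC[C@H](C(C)C)C(O)CCC1(C)OCCO1 | intermediate
7 | (Z)-1-bromo-2-ethoxyethene | CCO/C=C\Br | starting material
8 | (Z)-2-ethoxyvinyllithium | CCO/C=C\[Li] | intermediate
9 | (1Z,6R)-1-ethoxy-3-methyl-9-(2-methyl-1,3-dioxolan-2-yl)-6-(propan-2-yl)non-1-ene-3,7-diol (C3/C7 epimer mixture) | CCO/C=C\C(C)(O)CC[C@H](C(C)C)C(O)CCC1(C)OCCO1 | intermediate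
10 | (4R,8Z)-9-ethoxy-7-hydroxy-7-methyl-1-(2-methyl-1,3-dioxolan-2-yl)-4-(propan-2-yl)non-8-en-3-one (both C7 epimers) | CCO/C=C\C(C)(O)CC[C@H](C(C)C)C(=O)CCC1(C)OCCO1 | intermediate
11 | (2E,6R)-3-methyl-7,10-dioxo-6-(propan-2-yl)undec-2-enal | O=C/C=C(\C)CC[C@H](C(C)C)C(=O)CCC(C)=O | intermediate
12 | 2-[(1R,2S,3R)-2-hydroxy-1-methyl-2-(3-oxobutyl)-3-(propan-2-yl)cyclopentyl]acetaldehyde | O=CC[C@@]1(C)CC[C@H](C(C)C)[C@@]1(O)CCC(C)=O | intermediate
13 | (1R,3aR,5S,6R,8aS)-3a,6-dimethyl-1-(propan-2-yl)decahydroazulene-5,6,8a-triol | O[C@H]1C[C@@]2(C)CC[C@H](C(C)C)[C@@]2(O)CC[C@@]1(C)O | intermediate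
14 | (1R,3aR,6R,8aS)-6,8a-dihydroxy-3a,6-dimethyl-1-(propan-2-yl)octahydroazulen-5(1H)-one | O=C1C[C@@]2(C)CC[C@H](C(C)C)[C@@]2(O)CC[C@@]1(C)O | intermediate
15 | (1R,3aR,5R,6R,8aS)-3a,6-dimethyl-1-(propan-2-yl)decahydroazulene-5,6,8a-triol | O[C@@H]1C[C@@]2(C)CC[C@H](C(C)C)[C@@]2(O)CC[C@@]1(C)O | intermediate
16 | 4-methoxybenzoyl chloride | COc1ccc(C(Cl)=O)cc1 | starting material
17 | (1R,3aR,5R,6R,8aS)-6,8a-dihydroxy-3a,6-dimethyl-1-(propan-2-yl)decahydroazulen-5-yl 4-methoxybenzoate | COc1ccc(C(=O)O[C@@H]2C[C@@]3(C)CC[C@H](C(C)C)[C@@]3(O)CC[C@@]2(C)O)cc1 | target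

**Step count.** Total: 9 steps. Longest linear sequence: 9 steps (1 and 2 to 17).

**Steps most likely to fail**

Step 6. The samarium enolate formed after the first ring closure may add to the C10 ketone (aldol) before it is protonated. The unveiled aldehyde may be reduced to the primary alcohol instead of closing the seven-membered ring. The pinacol closure may show poor facial selectivity at C6, which cannot be corrected later. The fallback sets out from 11. SmI2 (2.2 equiv), HMPA, t-BuOH, THF at −78 °C is stopped after the first ring closure and 12 is isolated. McMurry coupling of the aldehyde and the methyl ketone of 12 (TiCl3(DME)1.5, Zn–Cu couple, DME, reflux, slow addition) should give the cycloheptene (1R,3aR,8aS)-3a,6-dimethyl-1-(propan-2-yl)-1,2,3,3a,4,7,8,8a-octahydroazulen-8a-ol F1. Epoxidation directed by the 8a-hydroxyl (VO(acac)2, t-BuOOH, CH2Cl2) should give the lower-face epoxide (1R,3aR,5R,6S,8aS)-5,6-epoxy-3a,6-dimethyl-1-(propan-2-yl)decahydroazulen-8a-ol F2. The syn hydroxyl cannot open this epoxide from the back. Acid hydrolysis (HClO4 cat., THF/H2O) should open it at the tertiary carbon C6 with inversion and give triol 15, where the fallback comes back to the route before step 9.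

Step 2. Chemoselectivity may be lost through attack of the Grignard reagent on the methyl ketone, or through base-induced intramolecular aldol condensation of the keto-aldehyde. The fallback sets out from 3. Aldehyde-selective reduction with NaBH(OAc)3 should give (5R)-5-(hydroxymethyl)-6-methylheptan-2-one F3. Addition of 8 (2.5 equiv) to its ketone should give (2R,6Z)-7-ethoxy-5-methyl-2-(propan-2-yl)hept-6-ene-1,5-diol F4. Parikh–Doering oxidation of the primary alcohol should give (2R,6Z)-7-ethoxy-5-hydroxy-5-methyl-2-(propan-2-yl)hept-6-enal F5, in which the aldehyde is the only carbonyl. Addition of Grignard reagent 5 (2.2 equiv) should then give 9, where the fallback comes back to the route.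

Step 8. Facial selectivity of hydride delivery may be poor: attack from the lower face returns the C5 epimer 13. Transannular hemiketal formation between the 8a-hydroxyl and the C5 ketone, or acyloin rearrangement of 14, may also intervene. The fallback sets out from 13 and replaces steps 7 to 9 by an inversion at C5 with the carboxylate. SOCl2 and Et3N should give the cyclic 5,6-sulfite of 13 F6. RuCl3 (cat.) and NaIO4 should oxidise it to the cyclic 5,6-sulfate of 13 F7. Cesium 4-methoxybenzoate in DMF should open it at the secondary carbon C5 with inversion to give the cesium 6-O-sulfate of 17 F8. Hydrolysis of the sulfate ester (H2SO4 cat., THF/H2O) should give 17, where the fallback comes back to the route.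

Further compounds
F1 | step 6 | (1R,3aR,8aS)-3a,6-dimethyl-1-(propan-2-yl)-1,2,3,3a,4,7,8,8a-octahydroazulen-8a-ol | CC1=CC[C@@]2(C)CC[C@H](C(C)C)[C@@]2(O)CC1
F2 | step 6 | (1R,3aR,5R,6S,8aS)-5,6-epoxy-3a,6-dimethyl-1-(propan-2-yl)decahydroazulen-8a-ol | O1[C@@H]2C[C@@]3(C)CC[C@H](C(C)C)[C@@]3(O)CC[C@]12C
F3 | step 2 | (5R)-5-(hydroxymethyl)-6-methylheptan-2-one | CC(=O)CC[C@H](C(C)C)CO
F4 | step 2 | (2R,6Z)-7-ethoxy-5-methyl-2-(propan-2-yl)hept-6-ene-1,5-diol (both C5 epimers) | CCO/C=C\C(C)(O)CC[C@H](C(C)C)CO
F5 | step 2 | (2R,6Z)-7-ethoxy-5-hydroxy-5-methyl-2-(propan-2-yl)hept-6-enal (both C5 epimers) | CCO/C=C\C(C)(O)CC[C@H](C(C)C)C=O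
F6 | step 8 | cyclic 5,6-sulfite of 13 | O=S1O[C@H]2C[C@@]3(C)CC[C@H](C(C)C)[C@@]3(O)CC[C@@]2(C)O1
F7 | step 8 | cyclic 5,6-sulfate of 13 | O=S1(=O)O[C@H]2C[C@@]3(C)CC[C@H](C(C)C)[C@@]3(O)CC[C@@]2(C)O1
F8 | step 8 | cesium 6-O-sulfate of 17 | COc1ccc(C(=O)O[C@@H]2C[C@@]3(C)CC[C@H](C(C)C)[C@@]3(O)CC[C@@]2(C)OS(=O)(=O)[O-])cc1.[Cs+]
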